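**Retrosynthetic overview**

1. Target 16 ⇐ exo-methylene alcohol 14 by alcohol oxidation and moving the C=C into conjugation.
2. 14 ⇐ epoxide 11 in one operation: Meinwald ring contraction (cyclohexene oxide → cyclopentane, quaternary C1 and a formyl group), then a type 2 carbonyl-ene closure of the seven-membered ring.
3. 11 ⇐ cyclohexenyl diol 7 (ester at C6–OH, TMS at C4–OH, face-selective epoxidation); 7 ⇐ anti-aldol 6 + isopropyl nucleophile.
4. 6 ⇐ linear dienolate of 3-methylcyclohex-2-en-1-one + 3-methylbut-3-enal (asymmetric aldol sets C5/C6; C4 and C1 follow by relay).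
5. Ring order: the six-membered carbocycle comes from the starting enone; the five- and seven-membered rings are formed together in step 7.

**Assumptions.** Atom labels used in the text: C1 = ring-fusion carbon bearing CH3; C2, C3 = cyclopentane CH2; C4 = C(OH)(iPr); C5 = ring-fusion CH; C6 = CH–O(aroyl); C7 = CH2; C8 = C(CH3)=; C9 = =CH; C10 = C=O. The target is (1S,4R,5S,6S). The carbinol at C10 in 13 and 14 forms as an epimer mixture, is left undefined and is oxidised in step 8.

**Step 1**
Reactants: 1 3-methylcyclohex-2-en-1-one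
Product: 2 3-methylcyclohexa-1,3-dien-1-yl acetate
Conditions: isopropenyl acetate (neat), p-TsOH·H2O (2 mol %), 95 °C, acetone distilled off
Reagents that add atoms: isopropenyl acetate CC(=C)OC(C)=O
Why: Acid-catalysed enol-ester exchange under equilibrating conditions gives the thermodynamically preferred through-conjugated, endocyclic dienol acetate, the regiodefined precursor of the linear dienolate; no stereocentre is formed.

**Step 2**
Reactants: 3 3-methylbut-3-en-1-ol
Product: 4 3-methylbut-3-enal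
Conditions: DMP (1.1 equiv), CH2Cl2, 0 °C; used at once as a cold solution
Reagents that add atoms: none
Why: Dess–Martin oxidation gives the aldehyde under non-basic conditions that do not move the 1,1-disubstituted double bond into conjugation; no stereocentre is formed.

**Step 3**
Reactants: 2 3-methylcyclohexa-1,3-dien-1-yl acetate; 4 3-methylbut-3-enal
Product: 6 (2S)-2-[(1S)-1-hydroxy-3-methylbut-3-en-1-yl]-3-methylcyclohex-3-en-1-one, via tin dienolate 5 (not isolated)
Conditions: Bu3SnOMe (1.05 equiv), neat, 25 °C, MeOAc removed in vacuo; then 4 (1.2 equiv), (R)-BINAP·AgOTf (10 mol %), THF, −20 °C; H2O work-up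
Reagents that add atoms: tributyltin methoxide CCCC[Sn](CCCC)(CCCC)OC (tin is carried only in intermediate 5)
Why: Methoxide cleavage of the enol acetate gives the tin dienolate, which reacts at its α-carbon through a closed six-membered transition state on the BINAP·AgOTf-bound aldehyde (silver-catalysed asymmetric aldol of a tin enolate), the ring-locked E-enolate giving the anti adduct and the (R)-ligand selecting the aldehyde face that leads to (2S,1S).

**Step 4**
Reactants: 6 (2S)-2-[(1S)-1-hydroxy-3-methylbut-3-en-1-yl]-3-methylcyclohex-3-en-1-one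
Product: 7 (1R,2S)-2-[(1S)-1-hydroxy-3-methylbut-3-en-1-yl]-3-methyl-1-(propan-2-yl)cyclohex-3-en-1-ol
Conditions: CeCl3 (3 equiv), iPrMgCl (3 equiv), THF, −78 °C; H2O quench
Reagents that add atoms: isopropylmagnesium chloride CC(C)[Mg]Cl
Why: The organocerium 1,2-addition suppresses enolisation, retro-aldol and β-hydride reduction and attacks the ketone from the ring face opposite the adjacent side chain, so the new tertiary hydroxyl is cis to the side chain (1R).

**Step 5**
Reactants: 7 (1R,2S)-2-[(1S)-1-hydroxy-3-methylbut-3-en-1-yl]-3-methyl-1-(propan-2-yl)cyclohex-3-en-1-ol; 8 3,4,5-trimethoxybenzoyl chloride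
Product: 10 (1S)-3-methyl-1-[(1S,6R)-2-methyl-6-(propan-2-yl)-6-(trimethylsilyloxy)cyclohex-2-en-1-yl]but-3-en-1-yl 3,4,5-trimethoxybenzoate, via monoester 9 (not isolated)
Conditions: 8 (1.1 equiv), Et3N, DMAP (10 mol %), CH2Cl2, 0 °C; then TMSOTf (1.3 equiv), 2,6-lutidine, −78 → 0 °C
Reagents that add atoms: trimethylsilyl trifluoromethanesulfonate C[Si](C)(C)OS(=O)(=O)C(F)(F)F
Why: DMAP-catalysed acylation discriminates the secondary from the hindered tertiary hydroxyl, and in-situ silylation caps the tertiary alcohol so that it can neither direct the peracid nor consume the Lewis acid later; no new stereocentre.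

**Step 6**
Reactants: 10 (1S)-3-methyl-1-[(1S,6R)-2-methyl-6-(propan-2-yl)-6-(trimethylsilyloxy)cyclohex-2-en-1-yl]but-3-en-1-yl 3,4,5-trimethoxybenzoate
Product: 11 (1S)-3-methyl-1-[(1R,2R,3R,6S)-1-methyl-3-(propan-2-yl)-3-(trimethylsilyloxy)-7-oxabicyclo[4.1.0]heptan-2-yl]but-3-en-1-yl 3,4,5-trimethoxybenzoate (oxirane oxygen trans to OTMS and to the side chain)
Conditions: m-CPBA (1.05 equiv), CH2Cl2/0.5 M aq. NaHCO3, 0 °C
Reagents that add atoms: m-chloroperoxybenzoic acid OOC(=O)c1cccc(Cl)c1
Why: Prilezhaev epoxidation prefers the more electron-rich trisubstituted ring alkene over the 1,1-disubstituted side-chain alkene and, under steric control, delivers oxygen to the face anti to the axial OTMS group and the neighbouring side chain.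

**Step 7**
Reactants: 11 (1S)-3-methyl-1-[(1R,2R,3R,6S)-1-methyl-3-(propan-2-yl)-3-(trimethylsilyloxy)-7-oxabicyclo[4.1.0]heptan-2-yl]but-3-en-1-yl 3,4,5-trimethoxybenzoate
Product: 14 (3R,3aS,4S,8aS)-3,8-dihydroxy-8a-methyl-6-methylidene-3-(propan-2-yl)decahydroazulen-4-yl 3,4,5-trimethoxybenzoate, via ring-contracted aldehyde 12 (not isolated), via silyl ether 13 (not isolated)
Conditions: Me2AlCl (3 equiv), CH2Cl2, −78 → −20 °C; then 1 M HCl/THF, 25 °C
Reagents that add atoms: none
Why: Proposed new method: Lewis-acid opening of the oxirane at its tertiary carbon C1 triggers a Meinwald-type semipinacol shift of the ring bond C10–C2 (the C10–O bond is axial in the chair with isopropyl and side chain equatorial, so no axial hydride competes), contracting the ring 6 → 5 with inversion at C1 and placing the formyl group on the face the oxirane occupied, trans to the side chain; the Me2AlCl-bound neopentyl aldehyde 12 is then captured by the 2-methylallyl terminus in a type 2 carbonyl-ene cyclisation that closes the trans-fused seven-membered ring, the closest known reactions being the Lewis-acid ring contraction of 1-methylcyclohexene oxides to 1-methylcyclopentanecarbaldehydes and Me2AlCl-promoted type 2 ene cyclisations of 6-methylhept-6-enals to 3-methylenecycloheptanols, and the acidic work-up removes the TMS group.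

**Step 8**
Reactants: 14 (3R,3aS,4S,8aS)-3,8-dihydroxy-8a-methyl-6-methylidene-3-(propan-2-yl)decahydroazulen-4-yl 3,4,5-trimethoxybenzoate
Product: 16 (3R,3aS,4S,8aS)-3-hydroxy-6,8a-dimethyl-8-oxo-3-(propan-2-yl)-1,2,3,3a,4,5,8,8a-octahydroazulen-4-yl 3,4,5-trimethoxybenzoate, via exo-methylene ketone 15 (not isolated)
Conditions: DMP (1.3 equiv), CH2Cl2, 25 °C; then p-TsOH·H2O (10 mol %), 25 °C
Reagents that add atoms: none
Why: Dess–Martin oxidation of the only oxidisable (secondary) alcohol gives the β,γ-unsaturated ketone, and acid-catalysed enolisation and reprotonation move the exocyclic double bond into conjugation (thermodynamic trisubstituted enone) without touching the four stereocentres.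

**Compound list**

1 | 3-methylcyclohex-2-en-1-one | CC1=CC(=O)CCC1 | starting material
2 | 3-methylcyclohexa-1,3-dien-1-yl acetate | CC(=O)OC1=CC(C)=CCC1 | intermediate
3 | 3-methylbut-3-en-1-ol | CC(=C)CCO | starting material
4 | 3-methylbut-3-enal | CC(=C)CC=O | intermediate
5 | tributyl[(3-methylcyclohexa-1,3-dien-1-yl)oxy]stannane | CCCC[Sn](CCCC)(CCCC)OC1=CC(C)=CCC1 | intermediate
6 | (2S)-2-[(1S)-1-hydroxy-3-methylbut-3-en-1-yl]-3-methylcyclohex-3-en-1-one | O[C@@H](CC(C)=C)[C@@H]1C(C)=CCCC1=O | intermediate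
7 | (1R,2S)-2-[(1S)-1-hydroxy-3-methylbut-3-en-1-yl]-3-methyl-1-(propan-2-yl)cyclohex-3-en-1-ol | O[C@@H](CC(C)=C)[C@@H]1C(C)=CCC[C@@]1(O)C(C)C | intermediate
8 | 3,4,5-trimethoxybenzoyl chloride | COc1cc(C(Cl)=O)cc(OC)c1OC | starting material
9 | (1S)-1-[(1S,6R)-6-hydroxy-2-methyl-6-(propan-2-yl)cyclohex-2-en-1-yl]-3-methylbut-3-en-1-yl 3,4,5-trimethoxybenzoate | COc1cc(C(=O)O[C@@H](CC(C)=C)[C@@H]2C(C)=CCC[C@@]2(O)C(C)C)cc(OC)c1OC | intermediate
10 | (1S)-3-methyl-1-[(1S,6R)-2-methyl-6-(propan-2-yl)-6-(trimethylsilyloxy)cyclohex-2-en-1-yl]but-3-en-1-yl 3,4,5-trimethoxybenzoate | COc1cc(C(=O)O[C@@H](CC(C)=C)[C@@H]2C(C)=CCC[C@@]2(O[Si](C)(C)C)C(C)C)cc(OC)c1OC | intermediate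
11 | (1S)-3-methyl-1-[(1R,2R,3R,6S)-1-methyl-3-(propan-2-yl)-3-(trimethylsilyloxy)-7-oxabicyclo[4.1.0]heptan-2-yl]but-3-en-1-yl 3,4,5-trimethoxybenzoate | COc1cc(C(=O)O[C@@H](CC(C)=C)[C@@H]2[C@@]3(C)O[C@H]3CC[C@@]2(O[Si](C)(C)C)C(C)C)cc(OC)c1OC | intermediate
12 | (1S)-1-[(1S,2S,5R)-2-formyl-2-methyl-5-(propan-2-yl)-5-(trimethylsilyloxy)cyclopentyl]-3-methylbut-3-en-1-yl 3,4,5-trimethoxybenzoate | O=C[C@@]1(C)CC[C@@](O[Si](C)(C)C)(C(C)C)[C@@H]1[C@H](CC(C)=C)OC(=O)c2cc(OC)c(OC)c(OC)c2 | intermediate
13 | (3R,3aS,4S,8aS)-8-hydroxy-8a-methyl-6-methylidene-3-(propan-2-yl)-3-(trimethylsilyloxy)decahydroazulen-4-yl 3,4,5-trimethoxybenzoate (C8 epimers) | COc1cc(C(=O)O[C@H]2CC(=C)CC(O)[C@@]3(C)CC[C@@](O[Si](C)(C)C)(C(C)C)[C@H]23)cc(OC)c1OC | intermediate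
14 | (3R,3aS,4S,8aS)-3,8-dihydroxy-8a-methyl-6-methylidene-3-(propan-2-yl)decahydroazulen-4-yl 3,4,5-trimethoxybenzoate (C8 epimers) | COc1cc(C(=O)O[C@H]2CC(=C)CC(O)[C@@]3(C)CC[C@@](O)(C(C)C)[C@H]23)cc(OC)c1OC | intermediate
15 | (3R,3aS,4S,8aS)-3-hydroxy-8a-methyl-6-methylidene-8-oxo-3-(propan-2-yl)decahydroazulen-4-yl 3,4,5-trimethoxybenzoate | COc1cc(C(=O)O[C@H]2CC(=C)CC(=O)[C@@]3(C)CC[C@@](O)(C(C)C)[C@H]23)cc(OC)c1OC | intermediate
16 | (3R,3aS,4S,8aS)-3-hydroxy-6,8a-dimethyl-8-oxo-3-(propan-2-yl)-1,2,3,3a,4,5,8,8a-octahydroazulen-4-yl 3,4,5-trimethoxybenzoate | COc1cc(C(=O)O[C@H]2CC(C)=CC(=O)[C@@]3(C)CC[C@@](O)(C(C)C)[C@H]23)cc(OC)c1OC | target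

**Step count.** Total: 8 steps. Longest linear sequence: 7 steps (1, 3, 4, 5, 6, 7, 8 from 3-methylcyclohex-2-en-1-one); step 2 is a one-step side branch.

**Three steps most likely to fail**

Step 7 (ring contraction/ene cascade). Three things can go wrong: the side-chain alkene may intercept the C1 cation (epoxide–olefin cyclisation to a six-membered ring) before the ring bond migrates; a hydride may shift instead to give the cyclohexanone; or the neopentyl aldehyde may not undergo the ene closure. The fallback separates the two events and closes the seven-membered ring by metathesis; it does not cure interception of the cation by the alkene. It sets out from 11 and returns at 16. The oxirane is rearranged alone (BF3·OEt2, CH2Cl2, −78 °C, short contact) and aldehyde 12 is isolated. CH2=CHMgBr (THF, −78 °C) adds to the aldehyde to give (1S)-1-[(1S,2S,5R)-2-(1-hydroxyprop-2-en-1-yl)-2-methyl-5-(propan-2-yl)-5-(trimethylsilyloxy)cyclopentyl]-3-methylbut-3-en-1-yl 3,4,5-trimethoxybenzoate F1. DMP oxidises it to the vinyl ketone (1S)-3-methyl-1-[(1S,2S,5R)-2-methyl-2-(prop-2-enoyl)-5-(propan-2-yl)-5-(trimethylsilyloxy)cyclopentyl]but-3-en-1-yl 3,4,5-trimethoxybenzoate F2. Ring-closing metathesis with the second-generation Hoveyda–Grubbs catalyst (toluene, 80 °C) forms the trisubstituted enone (3R,3aS,4S,8aS)-6,8a-dimethyl-8-oxo-3-(propan-2-yl)-3-(trimethylsilyloxy)-1,2,3,3a,4,5,8,8a-octahydroazulen-4-yl 3,4,5-trimethoxybenzoate F3, and 1 M HCl/THF removes the silyl group to give 16.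

Step 3 (asymmetric aldol). The precedent for this aldol is a saturated cyclic tin enolate with aromatic aldehydes. Here the enolate is a dienolate (α- versus γ-attack), the aldehyde is aliphatic and prone to isomerise, and the ligand sense is assigned by analogy (the enantiomeric ligand is used if the sense is opposite). The fallback replaces catalyst control by resolution; it sets out from 2 and 4 and returns at 6. MeLi (2 equiv, THF, −78 °C) cleaves 2 to the lithium dienolate, which adds to 4 through the same closed transition state to give the racemic anti aldol, that is 6 together with its enantiomer (2R)-2-[(1R)-1-hydroxy-3-methylbut-3-en-1-yl]-3-methylcyclohex-3-en-1-one F4. Burkholderia cepacia lipase with vinyl acetate acetylates the (1R)-carbinol of F4 (the fast-reacting enantiomer by the usual large/medium-group rule) to (1R)-3-methyl-1-[(1R)-2-methyl-6-oxocyclohex-2-en-1-yl]but-3-en-1-yl acetate F5, and unreacted 6 is separated by chromatography.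

Step 6 (epoxidation). The peracid may also attack the unhindered side-chain alkene, and the facial preference rests on substrate sterics alone. The fallback moves from substrate control to catalyst control; it sets out from 10 and returns at 11 with no new compound. It uses the Shi fructose-derived ketone (the enantiomer matched to the substrate bias, 30 mol %) with KHSO5 (as 2KHSO5·KHSO4·K2SO4) and K2CO3 in MeCN/dimethoxymethane/aqueous buffer at 0 °C. The chiral dioxirane is a poor oxidant for 1,1-disubstituted terminal alkenes and imposes its own facial selectivity on the trisubstituted ring alkene.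

**Further compounds**

F1 | step 7 | (1S)-1-[(1S,2S,5R)-2-(1-hydroxyprop-2-en-1-yl)-2-methyl-5-(propan-2-yl)-5-(trimethylsilyloxy)cyclopentyl]-3-methylbut-3-en-1-yl 3,4,5-trimethoxybenzoate | C=CC(O)[C@@]1(C)CC[C@@](O[Si](C)(C)C)(C(C)C)[C@@H]1[C@H](CC(C)=C)OC(=O)c2cc(OC)c(OC)c(OC)c2
F2 | step 7 | (1S)-3-methyl-1-[(1S,2S,5R)-2-methyl-2-(prop-2-enoyl)-5-(propan-2-yl)-5-(trimethylsilyloxy)cyclopentyl]but-3-en-1-yl 3,4,5-trimethoxybenzoate | C=CC(=O)[C@@]1(C)CC[C@@](O[Si](C)(C)C)(C(C)C)[C@@H]1[C@H](CC(C)=C)OC(=O)c2cc(OC)c(OC)c(OC)c2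
F3 | step 7 | (3R,3aS,4S,8aS)-6,8a-dimethyl-8-oxo-3-(propan-2-yl)-3-(trimethylsilyloxy)-1,2,3,3a,4,5,8,8a-octahydroazulen-4-yl 3,4,5-trimethoxybenzoate | COc1cc(C(=O)O[C@H]2CC(C)=CC(=O)[C@@]3(C)CC[C@@](O[Si](C)(C)C)(C(C)C)[C@H]23)cc(OC)c1OC
F4 | step 3 | (2R)-2-[(1R)-1-hydroxy-3-methylbut-3-en-1-yl]-3-methylcyclohex-3-en-1-one | O[C@H](CC(C)=C)[C@H]1C(C)=CCCC1=O
F5 | step 3 | (1R)-3-methyl-1-[(1R)-2-methyl-6-oxocyclohex-2-en-1-yl]but-3-en-1-yl acetate | CC(=O)O[C@H](CC(C)=C)[C@H]1C(C)=CCCC1=O
F0 | step 6 | none | none
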